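Everything rests on disconnecting three bonds around C13: O9–C13 in ring C, and C14–C15 and C15–O16 in ring D. The feature exploited is this spiro atom itself: it is shared by the tetrahydrofuran ring C, whose oxygen it carries, and by the butyrolactone ring D, where the carbonyl C15 is the only atom between C14 and the oxygen on C16. A C13=C14 methylidene flanked by hydroxyls at C9 and C16 can therefore be stitched up with carbon monoxide: one palladium-catalysed oxycarbonylation closes both rings, creates C13 and brings in C15. Its substrate is a sclareolide-derived 15-norlabd-13(14)-ene-9α,16-diol whose cis 7β,8β-diol is masked as an acetonide.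

Key step: step 12

Remarks on the chemistry (labdane numbering; β is the face of the C10 methyl; 5α-H and 10β-CH3 are carried unchanged from sclareolide):
- The cascade substrate, the cascade product and the target carry the same configurations (8β-O with 8α-CH3, 9α-O, 13S), so no structure needed correction.
- The substrate of the cascade is kept as an acetonide. Around it, C7 is oxidised before the second alkene is present, the C16 hydroxyl stays silylated until the step before the cascade, and p-benzoquinone is the reoxidant in place of a copper salt.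
- Which antipode of the bis(oxazoline) is matched to the substrate cannot be predicted; the (S,S) form is written and the (R,R) form is screened alongside it.

Step 1
Reactants: 1 (+)-sclareolide
Product: 2 methyl 13,14,15,16-tetranorlabd-8(9)-en-12-oate
Conditions: H2SO4 (conc.), MeOH, reflux
Reagents that add atoms: methanol, CO
Why: Acid ionises the tertiary C8–O bond of the lactone, the C8 cation loses H9 (E1) and the acid is trapped by Fischer esterification; prolonged heating should equilibrate the alkene isomers toward the tetrasubstituted Δ8(9) position.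

Step 2
Reactants: 2 methyl 13,14,15,16-tetranorlabd-8(9)-en-12-oate
Product: 3 13,14,15,16-tetranorlabd-8(9)-en-12-ol
Conditions: LiAlH4, THF, 0 °C to rt
Reagents that add atoms: none
Why: Hydride reduction of the ester to the primary alcohol leaves the isolated tetrasubstituted alkene untouched.

Step 3
Reactants: 3 13,14,15,16-tetranorlabd-8(9)-en-12-ol
Product: 4 12-iodo-13,14,15,16-tetranorlabd-8(9)-ene
Conditions: I2, PPh3, imidazole, CH2Cl2, 0 °C to rt
Reagents that add atoms: iodine, [I][I]
Why: Appel-type iodination of the unhindered primary alcohol proceeds by SN2 displacement of the alkoxyphosphonium ion by iodide.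

Step 4
Reactants: 4 12-iodo-13,14,15,16-tetranorlabd-8(9)-ene
Product: 5 12-iodo-13,14,15,16-tetranorlabd-8(9)-en-7-one
Conditions: CrO3, 3,5-dimethylpyrazole, CH2Cl2, −20 °C
Reagents that add atoms: chromium trioxide, O=[Cr](=O)=O
Why: Allylic oxidation by the CrO3–3,5-dimethylpyrazole complex should take the ring methylene C7 in preference to the neopentyl-like C11 methylene, as is usual for labd-8-enes, and a primary alkyl iodide is inert to this oxidant; at this stage no second alkene can compete.

Step 5
Reactants: 6 2-bromoprop-2-en-1-ol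
Product: 7 [(2-bromoprop-2-en-1-yl)oxy](tert-butyl)diphenylsilane
Conditions: t-BuPh2SiCl, imidazole, CH2Cl2, 0 °C to rt
Reagents that add atoms: tert-butyl(chloro)diphenylsilane, CC(C)(C)[Si](Cl)(c1ccccc1)c1ccccc1
Why: Standard silylation of a primary allylic alcohol; the tert-butyldiphenylsilyl ether is chosen because it should survive the aqueous acid of step 9.

Step 6
Reactants: 5 12-iodo-13,14,15,16-tetranorlabd-8(9)-en-7-one; 7 [(2-bromoprop-2-en-1-yl)oxy](tert-butyl)diphenylsilane
Product: 9 16-(tert-butyldiphenylsilyloxy)-15-norlabda-8(9),13(14)-dien-7-one, via alkylzinc iodide 8 (not isolated)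
Conditions: Zn dust (I2-activated), DMA, 40 °C; then 7, PdCl2(dppf) (5 mol %), THF, 50 °C
Reagents that add atoms: zinc, [Zn] (retained in 8 only, not in 9)
Why: Negishi coupling: zinc inserts into the primary C–I bond to give an alkylzinc iodide that tolerates the enone, and palladium-catalysed sp3–sp2 coupling with the vinyl bromide forms the C12–C13 bond.

Step 7
Reactants: 9 16-(tert-butyldiphenylsilyloxy)-15-norlabda-8(9),13(14)-dien-7-one
Product: 10 16-(tert-butyldiphenylsilyloxy)-15-norlabda-8(9),13(14)-dien-7β-ol
Conditions: NaBH4, CeCl3·7H2O, MeOH, −40 °C to 0 °C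
Reagents that add atoms: none
Why: Luche reduction should give clean 1,2-reduction, with axial hydride delivery from the α face (away from the C10 methyl) setting the pseudo-equatorial 7β-hydroxyl, as in the reduction of steroidal 4-en-3-ones to 3β-ols.

Step 8
Reactants: 10 16-(tert-butyldiphenylsilyloxy)-15-norlabda-8(9),13(14)-dien-7β-ol
Product: 11 8β,9β-epoxy-16-(tert-butyldiphenylsilyloxy)-15-norlabd-13(14)-en-7β-ol
Conditions: VO(acac)2 (5 mol %), t-BuOOH (decane), CH2Cl2, 0 °C to rt
Reagents that add atoms: tert-butyl hydroperoxide, CC(C)(C)OO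
Why: Hydroxyl-directed epoxidation: the vanadium alkoxide of the 7β-alcohol delivers oxygen to the same (β) face of the tetrasubstituted alkene, setting C8 and C9 as known for the analogous cholest-4-en-3β-ol, while the side-chain alkene, which has no free allylic hydroxyl, should not react.

Step 9
Reactants: 11 8β,9β-epoxy-16-(tert-butyldiphenylsilyloxy)-15-norlabd-13(14)-en-7β-ol
Product: 12 16-(tert-butyldiphenylsilyloxy)-15-norlabd-13(14)-ene-7β,8β,9α-triol
Conditions: HClO4 (aq., cat.), THF–H2O (3:1), 0 °C to rt
Reagents that add atoms: water, O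
Why: Acid-catalysed trans-diaxial (Fürst–Plattner) epoxide opening: the C9–O bond, which is not deactivated by the neighbouring carbinol carbon, ionises and water attacks C9 from the α face with inversion, as in the opening of steroidal 9β,11β-epoxides at C9, giving the 8β,9α-diaxial diol.

Step 10
Reactants: 12 16-(tert-butyldiphenylsilyloxy)-15-norlabd-13(14)-ene-7β,8β,9α-triol
Product: 13 7β,8β-isopropylidenedioxy-16-(tert-butyldiphenylsilyloxy)-15-norlabd-13(14)-en-9α-ol
Conditions: 2,2-dimethoxypropane, PPTS (cat.), CH2Cl2, rt
Reagents that add atoms: 2,2-dimethoxypropane, COC(C)(C)OC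
Why: Acid-catalysed transketalisation engages only the cis 7β,8β-diol in a dioxolane, since the 8β,9α-diol is trans-diaxial and cannot be bridged, so the tertiary 9α-hydroxyl stays free.

Step 11
Reactants: 13 7β,8β-isopropylidenedioxy-16-(tert-butyldiphenylsilyloxy)-15-norlabd-13(14)-en-9α-ol
Product: 14 7β,8β-isopropylidenedioxy-15-norlabd-13(14)-ene-9α,16-diol
Conditions: Bu4NF, THF, 0 °C to rt
Reagents that add atoms: none
Why: Fluoride cleaves the Si–O bond selectively and frees the C16 hydroxyl without affecting the acetonide or the alkene.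

Step 12
Reactants: 14 7β,8β-isopropylidenedioxy-15-norlabd-13(14)-ene-9α,16-diol; 15 carbon monoxide
Product: 16 (13S)-9α,13-epoxy-7β,8β-isopropylidenedioxylabdan-15,16-olide
Conditions: Pd(O2CCF3)2 (10 mol %), (S,S)-Ph-box [2,2'-isopropylidenebis((4S)-4-phenyl-2-oxazoline)] (12 mol %), p-benzoquinone (2 equiv), CO (1 atm), CH2Cl2, rt
Reagents that add atoms: none
Why: Divalent palladium carrying the bis(oxazoline) binds the C13=C14 alkene, the tertiary 9α-hydroxyl adds to C13 (oxypalladation), the resulting C14–Pd bond has no β-hydrogen and so inserts CO, and the C16 hydroxyl captures the acylpalladium unit with release of zerovalent palladium, which p-benzoquinone reoxidises. The closest known reaction type is the palladium-catalysed hydroxycyclisation–carbonylation–lactonisation of alkenediols to bicyclic ether lactones, which tolerates tertiary hydroxyls and 1,1-disubstituted alkenes; because the lactonising hydroxyl here sits on the carbon attached to the internal alkene carbon, the two rings come out spiro-linked at C13 instead of fused. Ring C closes by 5-exo-trig attack of O9 on C13, and ring D closes by five-membered lactonisation, O16 attacking the acyl carbon C15 (5-exo-trig). The only new stereocentre, C13, is decided by which π-face of the alkene is attacked; C1 and the C17 methyl flank the forming ring almost equally, so little substrate bias is expected and the chiral ligand on palladium has to favour the face that puts C14 on the C8 side (13S). The step needs chemoselectivity for O9 over O8, secured by the acetonide, 5-exo Markovnikov regioselectivity, secured by the four-atom tether to a 1,1-disubstituted alkene, and lactonisation instead of ester formation, secured by the absence of an alcohol solvent; the copper-free, quinone-based reoxidation keeps the ligand on palladium and spares the acetonide from HCl.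

Step 13
Reactants: 16 (13S)-9α,13-epoxy-7β,8β-isopropylidenedioxylabdan-15,16-olide
Product: 17 (13S)-9α,13-epoxy-7β,8β-dihydroxylabdan-15,16-olide
Conditions: AcOH–H2O (4:1), 45 °C
Reagents that add atoms: none
Why: Mild aqueous acid hydrolyses the dioxolane while the lactone and the di-tertiary spiro ether should survive; base is avoided because a β-alkoxy lactone can open by retro-oxa-Michael reaction.

Step 14
Reactants: 17 (13S)-9α,13-epoxy-7β,8β-dihydroxylabdan-15,16-olide
Product: 18 (13S)-9α,13-epoxy-8β-hydroxy-7-oxolabdan-15,16-olide (target)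
Conditions: IBX, DMSO, rt
Reagents that add atoms: none
Why: IBX oxidises the secondary 7β-alcohol to the ketone without cleaving the 1,2-diol, the tertiary 8β-hydroxyl cannot be oxidised, and the neutral conditions leave C8, C9 and C13 untouched.

Compound list
1 | (+)-sclareolide | CC1(C)CCC[C@@]2(C)[C@H]1CC[C@@]3(C)OC(=O)C[C@H]23 | starting material
2 | methyl 13,14,15,16-tetranorlabd-8(9)-en-12-oate | CC1(C)CCC[C@@]2(C)[C@H]1CCC(C)=C2CC(=O)OC | intermediate
3 | 13,14,15,16-tetranorlabd-8(9)-en-12-ol | CC1(C)CCC[C@@]2(C)[C@H]1CCC(C)=C2CCO | intermediate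
4 | 12-iodo-13,14,15,16-tetranorlabd-8(9)-ene | CC1(C)CCC[C@@]2(C)[C@H]1CCC(C)=C2CCI | intermediate
5 | 12-iodo-13,14,15,16-tetranorlabd-8(9)-en-7-one | CC1(C)CCC[C@@]2(C)[C@H]1CC(=O)C(C)=C2CCI | intermediate
6 | 2-bromoprop-2-en-1-ol | OCC(Br)=C | starting material
7 | [(2-bromoprop-2-en-1-yl)oxy](tert-butyl)diphenylsilane | C=C(Br)CO[Si](c1ccccc1)(c1ccccc1)C(C)(C)C | intermediate
8 | (7-oxo-13,14,15,16-tetranorlabd-8(9)-en-12-yl)zinc iodide (not isolated) | CC1(C)CCC[C@@]2(C)[C@H]1CC(=O)C(C)=C2CC[Zn]I | intermediate
9 | 16-(tert-butyldiphenylsilyloxy)-15-norlabda-8(9),13(14)-dien-7-one | CC1(C)CCC[C@@]2(C)[C@H]1CC(=O)C(C)=C2CCC(=C)CO[Si](c1ccccc1)(c1ccccc1)C(C)(C)C | intermediate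
10 | 16-(tert-butyldiphenylsilyloxy)-15-norlabda-8(9),13(14)-dien-7β-ol | CC1(C)CCC[C@@]2(C)[C@H]1C[C@H](O)C(C)=C2CCC(=C)CO[Si](c1ccccc1)(c1ccccc1)C(C)(C)C | intermediate
11 | 8β,9β-epoxy-16-(tert-butyldiphenylsilyloxy)-15-norlabd-13(14)-en-7β-ol | CC1(C)CCC[C@@]2(C)[C@H]1C[C@H](O)[C@]3(C)O[C@]23CCC(=C)CO[Si](c1ccccc1)(c1ccccc1)C(C)(C)C | intermediate
12 | 16-(tert-butyldiphenylsilyloxy)-15-norlabd-13(14)-ene-7β,8β,9α-triol | CC1(C)CCC[C@@]2(C)[C@H]1C[C@H](O)[C@](C)(O)[C@]2(O)CCC(=C)CO[Si](c1ccccc1)(c1ccccc1)C(C)(C)C | intermediate
13 | 7β,8β-isopropylidenedioxy-16-(tert-butyldiphenylsilyloxy)-15-norlabd-13(14)-en-9α-ol | CC1(C)CCC[C@@]2(C)[C@H]1C[C@@H]3OC(C)(C)O[C@]3(C)[C@]2(O)CCC(=C)CO[Si](c1ccccc1)(c1ccccc1)C(C)(C)C | intermediate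
14 | 7β,8β-isopropylidenedioxy-15-norlabd-13(14)-ene-9α,16-diol (cascade substrate) | CC1(C)CCC[C@@]2(C)[C@H]1C[C@@H]3OC(C)(C)O[C@]3(C)[C@]2(O)CCC(=C)CO | intermediate
15 | carbon monoxide | [C-]#[O+] | starting material
16 | (13S)-9α,13-epoxy-7β,8β-isopropylidenedioxylabdan-15,16-olide (cascade product) | CC1(C)CCC[C@@]2(C)[C@H]1C[C@@H]3OC(C)(C)O[C@]3(C)[C@]24CC[C@]5(COC(=O)C5)O4 | intermediate
17 | (13S)-9α,13-epoxy-7β,8β-dihydroxylabdan-15,16-olide | CC1(C)CCC[C@@]2(C)[C@H]1C[C@H](O)[C@](C)(O)[C@]21CC[C@]2(COC(=O)C2)O1 | intermediate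
18 | (13S)-9α,13-epoxy-8β-hydroxy-7-oxolabdan-15,16-olide (CNP0208728.2) | CC1(C)CCC[C@@]2(C)[C@H]1CC(=O)[C@](C)(O)[C@]21CC[C@]2(COC(=O)C2)O1 | target

Total step count: 14 (13 on the main line plus the silylation of 6).
Longest linear sequence: 13 steps (steps 1–4 and 6–14, from 1).

Steps most likely to fail

1. Step 12. What may go wrong: weak or wrong π-facial discrimination at C13, sluggish attack of the hindered tertiary hydroxyl on the palladium-bound alkene, or oxidation of the allylic alcohol outrunning cyclisation. The fallback builds ring D first and ring C second, without carbonylation. Starting from 14, the primary C16 hydroxyl is acylated selectively (acryloyl chloride, Et3N, CH2Cl2, −78 °C) to give the acrylate ester F1. Ring-closing metathesis between the acrylate and the 1,1-disubstituted alkene (second-generation Grubbs catalyst, RuCl2(=CHPh)(PCy3)(H2IMes), toluene, 80 °C) gives the β-substituted butenolide F2 with loss of ethene. DBU (CH2Cl2, rt) then triggers intramolecular oxa-Michael addition of the 9α-hydroxyl to C13 (5-exo-trig), which rejoins the route at 16. This addition is reversible under the base, so C13 is set under thermodynamic control and material of the wrong configuration can be returned to the equilibrium through F2; C15 then stems from the acrylate.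

2. Step 9. What may go wrong: after ionisation of the C9–O bond the cation loses a proton toward C11 or undergoes a 1,2-shift faster than water traps it, or the silyl ether is cleaved. In the fallback the oxygen at C8 is delivered from inside the molecule and the oxirane oxygen stays on C9. Starting from 10, Boc2O and DMAP (CH2Cl2) give the tert-butyl carbonate F3. mCPBA (NaHCO3, CH2Cl2, 0 °C) should epoxidise the tetrasubstituted alkene from the open α face, anti to the C10 methyl and the carbonate, to give the 8α,9α-epoxide F4. BF3·OEt2 (CH2Cl2, −40 °C) lets the carbonate carbonyl oxygen open the oxirane at C8 from the β face (5-exo, trans-diaxial) with loss of isobutene, leaving the oxirane oxygen as the 9α-hydroxyl in the 7β,8β-cyclic carbonate F5. K2CO3 in MeOH removes the carbonate and rejoins the route at 12.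

3. Step 8. What may go wrong: oxygen delivery from a pseudo-equatorial hydroxyl to the β face, next to the C10 methyl, is slow, so that oxidation back to the enone or unselective epoxidation takes over. The fallback is the halohydrin route to the β-epoxide. Starting from 10, NBS (1 equiv, THF–H2O, 0 °C) should form the bromonium ion on the open α face of the more nucleophilic tetrasubstituted alkene, and water opens it trans-diaxially at C8 from the β face to give the 9α-bromo-7β,8β-diol F6. K2CO3 in MeOH then closes the 8β-alkoxide onto C9 with inversion and rejoins the route at 11, the same logic by which 9β,11β-epoxy steroids are made.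

Further compounds
F1 | step 12 | 16-acryloyloxy-7β,8β-isopropylidenedioxy-15-norlabd-13(14)-en-9α-ol | CC1(C)CCC[C@@]2(C)[C@H]1C[C@@H]3OC(C)(C)O[C@]3(C)[C@]2(O)CCC(=C)COC(=O)C=C
F2 | step 12 | 9α-hydroxy-7β,8β-isopropylidenedioxylabd-13-en-15,16-olide | CC1(C)CCC[C@@]2(C)[C@H]1C[C@@H]3OC(C)(C)O[C@]3(C)[C@]2(O)CCC4=CC(=O)OC4
F3 | step 9 | 7β-(tert-butoxycarbonyloxy)-16-(tert-butyldiphenylsilyloxy)-15-norlabda-8(9),13(14)-diene | CC1(C)CCC[C@@]2(C)[C@H]1C[C@H](OC(=O)OC(C)(C)C)C(C)=C2CCC(=C)CO[Si](c1ccccc1)(c1ccccc1)C(C)(C)C
F4 | step 9 | 7β-(tert-butoxycarbonyloxy)-8α,9α-epoxy-16-(tert-butyldiphenylsilyloxy)-15-norlabd-13(14)-ene | CC1(C)CCC[C@@]2(C)[C@H]1C[C@H](OC(=O)OC(C)(C)C)[C@@]3(C)O[C@@]23CCC(=C)CO[Si](c1ccccc1)(c1ccccc1)C(C)(C)C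
F5 | step 9 | 7β,8β-carbonyldioxy-16-(tert-butyldiphenylsilyloxy)-15-norlabd-13(14)-en-9α-ol | CC1(C)CCC[C@@]2(C)[C@H]1C[C@@H]3OC(=O)O[C@]3(C)[C@]2(O)CCC(=C)CO[Si](c1ccccc1)(c1ccccc1)C(C)(C)C
F6 | step 8 | 9α-bromo-16-(tert-butyldiphenylsilyloxy)-15-norlabd-13(14)-ene-7β,8β-diol | CC1(C)CCC[C@@]2(C)[C@H]1C[C@H](O)[C@](C)(O)[C@]2(Br)CCC(=C)CO[Si](c1ccccc1)(c1ccccc1)C(C)(C)C
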